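Ring atoms are counted from the carbonyl (C1) via the propenyl-bearing C2 and C3 to quaternary C4, then methoxy-bearing C5 and C6. Two features of this six-membered ring are exploited. Without the C2 and C5 groups it is a p-quinol whose symmetry plane contains C1 and C4, and its C4 and C5 oxygens are vicinal. The route rests on the C5–O disconnection. The C4 hydroxyl picks up phenylboronic acid and a chiral amine–thiourea sends the remaining B–OH oxygen to C5 of one enantiotopic enone arm. This single operation forms C5–O, closes a cis-fused dioxaborolane, sets C4 and C5 and leaves C2=C3 as the only enone. The precursor is the achiral 4-hydroxy-4-(arylpropenyl)cyclohexa-2,5-dienone.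

Key step: step 4

The thiourea pseudoenantiomer that selects the arm leading to the (4S,5S) series is the one used.

Configuration check: C4 of the target is S (ranking O > C5 > alkenyl carbon > C3). The same ranking holds from 12 onward, so the descriptor does not change along the route.

Step 1
Reactants: 1 4-iodo-1,2-dimethoxybenzene; 2 propyne
Product: 3 1,2-dimethoxy-4-(prop-1-yn-1-yl)benzene
Conditions: PdCl2(PPh3)2 (2 mol %), CuI (4 mol %), Et3N, THF, 2 (ca. 1 M in THF, 2 equiv), sealed flask, rt
Reagents that add atoms: none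
Why: Sonogashira coupling of an aryl iodide with a terminal alkyne runs at room temperature, and the closed vessel keeps the volatile alkyne in solution.

Step 2
Reactants: 3 1,2-dimethoxy-4-(prop-1-yn-1-yl)benzene
Product: 5 4-[(E)-2-iodoprop-1-en-1-yl]-1,2-dimethoxybenzene, via alkenylzirconocene chloride 4 (not isolated)
Conditions: Cp2Zr(H)Cl (1.5 equiv), THF, rt to 40 °C, dark; then I2 (1.6 equiv), THF, 0 °C
Reagents that add atoms: zirconocene chloride hydride Cp2Zr(H)Cl, [H][Zr](Cl)(C1C=CC=C1)C1C=CC=C1 (its H stays in 5, the metal fragment only in 4); iodine, II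
Why: Hydrozirconation adds H and Zr syn, a slight excess of the hydride equilibrates the regioisomers toward the one with the bulky zirconocene on the methyl-bearing carbon away from the aryl ring, and iodinolysis of C–Zr goes with retention, so iodine ends up trans to the aryl group (any minor regioisomer is removed by chromatography).

Step 3
Reactants: 5 4-[(E)-2-iodoprop-1-en-1-yl]-1,2-dimethoxybenzene; 6 4,4-dimethoxycyclohexa-2,5-dien-1-one
Product: 9 4-hydroxy-4-[(E)-1-(3,4-dimethoxyphenyl)prop-1-en-2-yl]cyclohexa-2,5-dien-1-one, via alkenyllithium 7 (not isolated), via ketal carbinol 8 (not isolated)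
Conditions: t-BuLi (2.05 equiv), Et2O, −78 °C; 6 in THF, −78 °C; then AcOH/H2O/THF added to the same flask, 0 °C to rt
Reagents that add atoms: tert-butyllithium, [Li]C(C)(C)C (lithium of 7 only); water, O
Why: Iodine–lithium exchange keeps the alkene geometry at −78 °C, the hard alkenyllithium adds 1,2 to the free carbonyl of the quinone monoketal (the classical masked-quinone route to p-quinols), and the doubly allylic dimethyl ketal of 8 (formed as its lithium alkoxide) hydrolyses in dilute acetic acid, which is too weak to ionise the tertiary carbinol or start a dienone–phenol rearrangement.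

Step 4
Reactants: 9 4-hydroxy-4-[(E)-1-(3,4-dimethoxyphenyl)prop-1-en-2-yl]cyclohexa-2,5-dien-1-one; 10 phenylboronic acid
Product: 12 (3aS,7aS)-7a-[(E)-1-(3,4-dimethoxyphenyl)prop-1-en-2-yl]-2-phenyl-3a,7a-dihydro-1,3,2-benzodioxaborol-5(4H)-one (cis-fused phenylboronate of the 4S,5S diol), via boronic hemiester 11 (not isolated)
Conditions: 10 (1.2 equiv), 1-[3,5-bis(trifluoromethyl)phenyl]-3-(6′-methoxycinchonan-9-yl)thiourea (15 mol %) of the required handedness (9-epi-quinidine or 9-epi-quinine series), 4 Å molecular sieves, toluene, rt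
Reagents that add atoms: none
Why: The tertiary C4–OH condenses reversibly with 10 to hemiester 11, the quinuclidine nitrogen of the catalyst engages the boron-bound hydroxyl and raises its nucleophilicity while the thiourea hydrogen-bonds the C1 carbonyl, and the oxygen then adds to C5 with protonation of the enolate at C6. This is the amine–thiourea-catalysed oxa-Michael addition of boronic acid hemiesters of γ-hydroxy enones, run on a cross-conjugated dienone in the manner of tethered desymmetrising oxa-Michael reactions of cyclohexadienones. The dioxaborolane (O–B–O–C4–C5) closes 5-exo-trig, because C5 enters the new ring and C6 stays outside it. C5 is set relative to C4 by the short O–B–O tether, which reaches only the face of C5 that carries the C4 oxygen (cis fusion), and C4 becomes stereogenic through the catalyst's choice between the enantiotopic C5=C6 and C3=C2 arms, so one recognition event fixes both centres. The step needs enantiotopic-group selectivity and mono-addition: the mirror plane through C1 and C4 makes the arms chemically identical so that only the catalyst can tell them apart, and after ring closure boron has no hydroxyl left, so C2=C3 stays intact. The styrenyl alkene is no Michael acceptor, the apolar near-neutral medium does not ionise the allylic C4–O bond, and recrystallisation of 12 offers a way to raise enantiopurity.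

Step 5
Reactants: 12 cis-fused phenylboronate (3aS,7aS)
Product: 13 (4S,5S)-4-[(E)-1-(3,4-dimethoxyphenyl)prop-1-en-2-yl]-4,5-dihydroxycyclohex-2-en-1-one
Conditions: pinacol (3 equiv), Et2O, rt
Reagents that add atoms: none
Why: In this boronic ester transesterification the tetrasubstituted diol pinacol forms the more stable phenylboronate, so an excess frees the diol under neutral, non-oxidising conditions that avoid Weitz–Scheffer epoxidation of the enone and retro-oxa-Michael loss of the C5 oxygen, with no bond to C4 or C5 broken.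

Step 6
Reactants: 13 (4S,5S)-diol
Product: 14 (4S,5S)-4-[(E)-1-(3,4-dimethoxyphenyl)prop-1-en-2-yl]-4,5-dimethoxycyclohex-2-en-1-one
Conditions: MeOTf (6 equiv), 2,6-di-tert-butylpyridine (8 equiv), CH2Cl2, 0 to 40 °C
Reagents that add atoms: methyl trifluoromethanesulfonate, COS(=O)(=O)C(F)(F)F
Why: O-Alkylation with methyl triflate buffered by a hindered non-nucleophilic pyridine needs no alkoxide, so E1cB loss of the β-oxygen at C5 is avoided, triflic acid is trapped before it can ionise the allylic C4–O bond, and both configurations persist because only O–H bonds are replaced.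

Step 7
Reactants: 14 (4S,5S)-dimethyl ether
Product: 15 (4S,5S)-4-[(E)-1-(3,4-dimethoxyphenyl)prop-1-en-2-yl]-2-iodo-4,5-dimethoxycyclohex-2-en-1-one
Conditions: I2 (2 equiv), pyridine/CH2Cl2 (1:1), 0 °C to rt, dark
Reagents that add atoms: iodine, II
Why: α-Iodination of enones with I2/pyridine (Baylis–Hillman-type addition of pyridine at C3, iodination of the enolate at C2, loss of pyridine) is established for 4,4-disubstituted cyclohexenones, C2=C3 is the only enone present, and pyridine is too weak a base to eliminate the C5 methoxy group.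

Step 8
Reactants: 15 (4S,5S)-2-iodoenone; 16 (E)-prop-1-en-1-ylboronic acid
Product: 17 (4S,5S)-4-[(E)-1-(3,4-dimethoxyphenyl)prop-1-en-2-yl]-4,5-dimethoxy-2-[(E)-prop-1-en-1-yl]cyclohex-2-en-1-one
Conditions: 16 (1.5 equiv), PdCl2(PhCN)2 (5 mol %), AsPh3 (10 mol %), Ag2O (1.6 equiv), THF/H2O (8:1), rt, dark
Reagents that add atoms: none
Why: Suzuki–Miyaura coupling of 2-iodoenones under silver oxide/triphenylarsine promotion proceeds at room temperature with retention of both alkene geometries and avoids hot carbonate or hydroxide, which would expel the β-methoxy group.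

Step 9
Reactants: 17 (4S,5S)-2-propenyl enone
Product: 18 C1-O-trimethylsilyl dienol ether of 17 (double bonds C1=C6 and C2=C3; 4S,5S)
Conditions: TMSCl (3 equiv), then LiHMDS (1.3 equiv), THF, −78 °C (internal quench); Et3N, pentane, cold aq NaHCO3 wash; used without chromatography
Reagents that add atoms: chlorotrimethylsilane, C[Si](C)(C)Cl
Why: Kinetic α′-deprotonation (C6–H2 is the only acidic position) with the silyl chloride already present traps the lithium enolate as the cross-conjugated silyloxydiene before it can expel methoxide from C5.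

Step 10
Reactants: 18 silyl dienol ether
Product: 19 (4S)-4-[(E)-1-(3,4-dimethoxyphenyl)prop-1-en-2-yl]-4,5-dimethoxy-2-[(E)-prop-1-en-1-yl]cyclohexa-2,5-dien-1-one
Conditions: Pd(OAc)2 (1.1 equiv), MeCN, rt
Reagents that add atoms: none
Why: In the Saegusa–Ito oxidation the silyl enol ether becomes a C6-bound palladium enolate whose β-hydride elimination removes the hydridic, oxygen-activated C5–H (as in the conversion of tetrahydropyran-4-ones into dihydropyranones), so C5 becomes sp2 and the untouched C4 remains as the single stereocentre with S configuration.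

Compound list
1 | 4-iodo-1,2-dimethoxybenzene | COc1ccc(I)cc1OC | starting material
2 | propyne | CC#C | starting material
3 | 1,2-dimethoxy-4-(prop-1-yn-1-yl)benzene | CC#Cc1ccc(OC)c(OC)c1 | intermediate
4 | chloro[(E)-1-(3,4-dimethoxyphenyl)prop-1-en-2-yl]zirconocene (Cp rings drawn σ-bound in the SMILES) | Cl[Zr](C1C=CC=C1)(C1C=CC=C1)/C(C)=C/c1ccc(OC)c(OC)c1 | intermediate
5 | 4-[(E)-2-iodoprop-1-en-1-yl]-1,2-dimethoxybenzene | I/C(C)=C/c1ccc(OC)c(OC)c1 | intermediate
6 | 4,4-dimethoxycyclohexa-2,5-dien-1-one | COC1(OC)C=CC(=O)C=C1 | starting material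
7 | [1-(3,4-dimethoxyphenyl)prop-1-en-2-yl]lithium, Li trans to aryl (formally Z because Li ranks below CH3) | [Li]/C(C)=C/c1ccc(OC)c(OC)c1 | intermediate
8 | 1-[(E)-1-(3,4-dimethoxyphenyl)prop-1-en-2-yl]-4,4-dimethoxycyclohexa-2,5-dien-1-ol | COC1(OC)C=CC(O)(/C(C)=C/c2ccc(OC)c(OC)c2)C=C1 | intermediate
9 | 4-hydroxy-4-[(E)-1-(3,4-dimethoxyphenyl)prop-1-en-2-yl]cyclohexa-2,5-dien-1-one | O=C1C=CC(O)(/C(C)=C/c2ccc(OC)c(OC)c2)C=C1 | intermediate
10 | phenylboronic acid | OB(O)c1ccccc1 | starting material
11 | phenylboronic acid mono(quinol) ester, C4–O–B(OH)Ph | O=C1C=CC(OB(O)c2ccccc2)(/C(C)=C/c2ccc(OC)c(OC)c2)C=C1 | intermediate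
12 | (3aS,7aS)-7a-[(E)-1-(3,4-dimethoxyphenyl)prop-1-en-2-yl]-2-phenyl-3a,7a-dihydro-1,3,2-benzodioxaborol-5(4H)-one | O=C1C=C[C@@]2(/C(C)=C/c3ccc(OC)c(OC)c3)OB(c4ccccc4)O[C@H]2C1 | intermediate
13 | (4S,5S)-4-[(E)-1-(3,4-dimethoxyphenyl)prop-1-en-2-yl]-4,5-dihydroxycyclohex-2-en-1-one | O=C1C=C[C@](O)(/C(C)=C/c2ccc(OC)c(OC)c2)[C@@H](O)C1 | intermediate
14 | (4S,5S)-4-[(E)-1-(3,4-dimethoxyphenyl)prop-1-en-2-yl]-4,5-dimethoxycyclohex-2-en-1-one | O=C1C=C[C@](OC)(/C(C)=C/c2ccc(OC)c(OC)c2)[C@@H](OC)C1 | intermediate
15 | (4S,5S)-4-[(E)-1-(3,4-dimethoxyphenyl)prop-1-en-2-yl]-2-iodo-4,5-dimethoxycyclohex-2-en-1-one | O=C1C(I)=C[C@](OC)(/C(C)=C/c2ccc(OC)c(OC)c2)[C@@H](OC)C1 | intermediate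
16 | (E)-prop-1-en-1-ylboronic acid | C/C=C/B(O)O | starting material
17 | (4S,5S)-4-[(E)-1-(3,4-dimethoxyphenyl)prop-1-en-2-yl]-4,5-dimethoxy-2-[(E)-prop-1-en-1-yl]cyclohex-2-en-1-one | O=C1C(/C=C/C)=C[C@](OC)(/C(C)=C/c2ccc(OC)c(OC)c2)[C@@H](OC)C1 | intermediate
18 | C1-O-trimethylsilyl dienol ether of 17 (C1=C6, C2=C3; 4S,5S) | C[Si](C)(C)OC=1C(/C=C/C)=C[C@](OC)(/C(C)=C/c2ccc(OC)c(OC)c2)[C@@H](OC)C=1 | intermediate
19 | (4S)-4-[(E)-1-(3,4-dimethoxyphenyl)prop-1-en-2-yl]-4,5-dimethoxy-2-[(E)-prop-1-en-1-yl]cyclohexa-2,5-dien-1-one | C/C=C/C1=C[C@](OC)(/C(C)=C/c2ccc(OC)c(OC)c2)C(OC)=CC1=O | target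

Total step count: 10. Longest linear sequence: 10 (1 to 19).

Steps most likely to fail

Step 4. The catalyst may discriminate the two enantiotopic arms poorly. The hindered tertiary hydroxyl may condense slowly with boron. Reversible ring opening (retro-oxa-Michael) under the basic catalyst may erode enantiopurity. The fallback replaces asymmetric catalysis by a racemic tether plus resolution. It sets out from 9 and closes the same boron tether with 10 and an achiral amine (Et3N as catalyst, 4 Å sieves, toluene). This gives 12 as a racemate with its mirror image, the (3aR,7aR)-boronate F1. Pinacol exchange then gives 13 together with the (4R,5R)-diol F2. Preparative chromatography on a chiral stationary phase (supercritical CO2/MeOH, amylose tris(3,5-dimethylphenylcarbamate)) separates the two, and the route is rejoined at 13.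

Step 6. Alkylation of the hindered tertiary hydroxyl may stall. Long exposure to the strong electrophile may also ionise the allylic, styrene-conjugated C4–O bond and scramble C4. The fallback moves the tertiary O-methylation to the end, where the ring is a vinylogous ester without a β-leaving group and a true alkoxide can be used.
- It sets out from 13. Only the secondary hydroxyl is methylated (MeOTf, 1.2 equiv, 2,6-di-tert-butylpyridine, 0 °C) to give the 4-hydroxy-5-methoxy enone F3.
- I2/pyridine gives the 2-iodo-4-hydroxy enone F4.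
- Coupling with 16 under the conditions of step 8 gives the 2-propenyl-4-hydroxy enone F5.
- Excess TMSCl/LiHMDS (−78 to 0 °C) gives the bis-silylated dienol ether F6.
- Pd(OAc)2 in MeCN gives the 4-trimethylsilyloxy dienone F7.
- TBAF/AcOH gives the free quinol F8.
- NaH/MeI (THF, 0 °C) converts the quinol into 19, where the route is rejoined.

Step 10. Methoxide may be expelled from the C6-palladated ketone in competition with β-hydride elimination. Protodesilylation may return the ketone, or the diene may tie up the metal. The fallback is metal-free and sets out from 17, bypassing 18. The ketone is deprotonated with LiHMDS (THF, −78 °C) and treated with N-tert-butylbenzenesulfinimidoyl chloride (Mukaiyama dehydrogenation). The enolate is sulfur-functionalised at C6 anti to the C5 methoxy group to give the C6 sulfilimine F9. Its basic nitrogen removes the only available syn hydrogen, C5–H, through a five-membered transition state at −78 °C, which delivers 19 directly.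

Further compounds
F1 | step 4 | (3aR,7aR)-7a-[(E)-1-(3,4-dimethoxyphenyl)prop-1-en-2-yl]-2-phenyl-3a,7a-dihydro-1,3,2-benzodioxaborol-5(4H)-one | O=C1C=C[C@]2(/C(C)=C/c3ccc(OC)c(OC)c3)OB(c4ccccc4)O[C@@H]2C1
F2 | step 4 | (4R,5R)-4-[(E)-1-(3,4-dimethoxyphenyl)prop-1-en-2-yl]-4,5-dihydroxycyclohex-2-en-1-one | O=C1C=C[C@@](O)(/C(C)=C/c2ccc(OC)c(OC)c2)[C@H](O)C1
F3 | step 6 | (4S,5S)-4-[(E)-1-(3,4-dimethoxyphenyl)prop-1-en-2-yl]-4-hydroxy-5-methoxycyclohex-2-en-1-one | O=C1C=C[C@](O)(/C(C)=C/c2ccc(OC)c(OC)c2)[C@@H](OC)C1
F4 | step 6 | (4S,5S)-4-[(E)-1-(3,4-dimethoxyphenyl)prop-1-en-2-yl]-4-hydroxy-2-iodo-5-methoxycyclohex-2-en-1-one | O=C1C(I)=C[C@](O)(/C(C)=C/c2ccc(OC)c(OC)c2)[C@@H](OC)C1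
F5 | step 6 | (4S,5S)-4-[(E)-1-(3,4-dimethoxyphenyl)prop-1-en-2-yl]-4-hydroxy-5-methoxy-2-[(E)-prop-1-en-1-yl]cyclohex-2-en-1-one | O=C1C(/C=C/C)=C[C@](O)(/C(C)=C/c2ccc(OC)c(OC)c2)[C@@H](OC)C1
F6 | step 6 | C1-O-trimethylsilyl dienol ether and C4-O-trimethylsilyl ether of F5 (4S,5S) | C[Si](C)(C)OC=1C(/C=C/C)=C[C@](O[Si](C)(C)C)(/C(C)=C/c2ccc(OC)c(OC)c2)[C@@H](OC)C=1
F7 | step 6 | (4S)-4-[(E)-1-(3,4-dimethoxyphenyl)prop-1-en-2-yl]-5-methoxy-2-[(E)-prop-1-en-1-yl]-4-(trimethylsilyloxy)cyclohexa-2,5-dien-1-one | O=C1C(/C=C/C)=C[C@](O[Si](C)(C)C)(/C(C)=C/c2ccc(OC)c(OC)c2)C(OC)=C1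
F8 | step 6 | (4S)-4-[(E)-1-(3,4-dimethoxyphenyl)prop-1-en-2-yl]-4-hydroxy-5-methoxy-2-[(E)-prop-1-en-1-yl]cyclohexa-2,5-dien-1-one | O=C1C(/C=C/C)=C[C@](O)(/C(C)=C/c2ccc(OC)c(OC)c2)C(OC)=C1
F9 | step 10 | 6-(N-tert-butyl-S-phenylsulfinimidoyl) derivative of 17, sulfur substituent trans to the C5 methoxy group, configuration at sulfur undefined | O=C1C(/C=C/C)=C[C@](OC)(/C(C)=C/c2ccc(OC)c(OC)c2)[C@@H](OC)[C@@H]1S(=NC(C)(C)C)c1ccccc1
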